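**Retrosynthetic overview**
1. Target 21 ⇐ one-pot hydrogenolysis (two ArO–Bn bonds and one benzylic C–OAc bond) of the acetylated aldol adduct 20.
2. Key disconnection C3–C(benzylic): aldol addition of the dianion of α-hydroxy lactone 16 to O-benzylvanillin 17. The aldehyde enters anti to the C4 arylmethyl group, which sets the quaternary C3 with its OH cis to the C4 substituent.
3. 16 ⇐ enolate hydroxylation of (R)-β-(arylmethyl)-γ-butyrolactone 14.
4. 14 ⇐ Evans alkylation of N-(3-arylpropanoyl)oxazolidinone 9 with tert-butyl bromoacetate (sets C4), then reduction and lactonization. The lactone is the only ring built, and it is closed before either C3 substituent is introduced.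
5. 9 ⇐ syringaldehyde 1 by benzylation, Wittig olefination, conjugate reduction, saponification and N-acylation.

Assumption: 3, 7, 10, 17 and the amide bases (as solutions) are bought; 16 is carried as its 3,4-trans-major epimer mixture because C3 is made planar again in step 9.

**Step 1**
Reactants: 1 syringaldehyde (4-hydroxy-3,5-dimethoxybenzaldehyde)
Product: 2 4-(benzyloxy)-3,5-dimethoxybenzaldehyde
Conditions: BnBr (1.2 equiv), K2CO3 (2 equiv), DMF, 60 °C
Reagents that add atoms: benzyl bromide, BrCc1ccccc1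
Why: Williamson ether synthesis on the phenoxide installs a benzyl ether that survives every later base, hydride and oxidant and is removed in the final hydrogenolysis.

**Step 2**
Reactants: 2 4-(benzyloxy)-3,5-dimethoxybenzaldehyde; 3 methyl (triphenylphosphoranylidene)acetate
Product: 4 methyl (E)-3-[4-(benzyloxy)-3,5-dimethoxyphenyl]prop-2-enoate
Conditions: toluene, 90 °C
Reagents that add atoms: none
Why: Wittig olefination with a stabilized ylide gives the E-cinnamate cleanly, and the alkene geometry is erased in the next step anyway.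

**Step 3**
Reactants: 4 methyl (E)-3-[4-(benzyloxy)-3,5-dimethoxyphenyl]prop-2-enoate
Product: 5 methyl 3-[4-(benzyloxy)-3,5-dimethoxyphenyl]propanoate
Conditions: NaBH4 (3 equiv), NiCl2·6H2O (0.3 equiv), MeOH–THF, 0 °C
Reagents that add atoms: none
Why: Conjugate reduction with in situ Ni2B saturates the cinnamate C=C without hydrogenolysis of the aryl benzyl ether or reduction of the ester.

**Step 4**
Reactants: 5 methyl 3-[4-(benzyloxy)-3,5-dimethoxyphenyl]propanoate
Product: 6 3-[4-(benzyloxy)-3,5-dimethoxyphenyl]propanoic acid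
Conditions: LiOH·H2O (3 equiv), THF–MeOH–H2O, rt; then 1 M HCl
Reagents that add atoms: lithium hydroxide, [Li+].[OH-]
Why: Saponification of an unhindered methyl ester is quantitative and leaves the benzyl and methyl aryl ethers untouched.

**Step 5**
Reactants: 6 3-[4-(benzyloxy)-3,5-dimethoxyphenyl]propanoic acid; 7 (S)-4-benzyloxazolidin-2-one
Product: 9 (S)-4-benzyl-3-{3-[4-(benzyloxy)-3,5-dimethoxyphenyl]propanoyl}oxazolidin-2-one, via mixed pivalic anhydride 8 (not isolated)
Conditions: PivCl, Et3N, THF, −20 °C; then 7, LiCl, −20 °C → rt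
Reagents that add atoms: none
Why: N-acylation of the oxazolidinone through a mixed anhydride, which is attacked selectively at the less hindered (non-pivaloyl) carbonyl.

**Step 6**
Reactants: 9 (S)-4-benzyl-3-{3-[4-(benzyloxy)-3,5-dimethoxyphenyl]propanoyl}oxazolidin-2-one; 10 tert-butyl bromoacetate
Product: 12 tert-butyl (3R)-3-{[(4S)-4-benzyl-2-oxooxazolidin-3-yl]carbonyl}-4-[4-(benzyloxy)-3,5-dimethoxyphenyl]butanoate, via sodium Z-enolate 11 (not isolated)
Conditions: NaN(SiMe3)2 (1.1 equiv), THF, −78 °C; then 10, −78 → −40 °C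
Reagents that add atoms: none
Why: Evans asymmetric alkylation, in which the chelated Z-enolate is alkylated on the face opposite the auxiliary's C4 benzyl group, sets the future lactone C4 as R (typically ≥95:5, minor isomer removed by chromatography).

**Step 7**
Reactants: 12 tert-butyl (3R)-3-{[(4S)-4-benzyl-2-oxooxazolidin-3-yl]carbonyl}-4-[4-(benzyloxy)-3,5-dimethoxyphenyl]butanoate
Product: 14 (R)-4-[4-(benzyloxy)-3,5-dimethoxybenzyl]dihydrofuran-2(3H)-one, via hydroxy tert-butyl ester 13 (not isolated)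
Conditions: LiBH4 (1.5 equiv), MeOH (1.5 equiv), THF, 0 °C; then TsOH·H2O (0.1 equiv), CH2Cl2, rt
Reagents that add atoms: none
Why: Chemoselective borohydride reduction of the activated imide carbonyl (the tert-butyl ester is spared) followed by acid-catalysed lactonization closes the ring without touching the stereocentre, and the auxiliary is recovered.

**Step 8**
Reactants: 14 (R)-4-[4-(benzyloxy)-3,5-dimethoxybenzyl]dihydrofuran-2(3H)-one
Product: 16 (3R,4S)-4-[4-(benzyloxy)-3,5-dimethoxybenzyl]-3-hydroxydihydrofuran-2(3H)-one, via potassium lactone enolate 15 (not isolated)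
Conditions: KN(SiMe3)2 (1.2 equiv), THF, −78 °C; then 2-(phenylsulfonyl)-3-phenyloxaziridine (1.3 equiv), −78 °C; AcOH quench
Reagents that add atoms: 2-(phenylsulfonyl)-3-phenyloxaziridine, O=S(=O)(N1OC1c1ccccc1)c1ccccc1
Why: Davis enolate hydroxylation transfers oxygen anti to the C4 substituent to give mainly the 3,4-trans alcohol, and the C3 configuration does not matter because C3 is planar again in step 9.

**Step 9**
Reactants: 16 (3R,4S)-4-[4-(benzyloxy)-3,5-dimethoxybenzyl]-3-hydroxydihydrofuran-2(3H)-one; 17 4-(benzyloxy)-3-methoxybenzaldehyde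
Product: 19 (3R,4S)-4-[4-(benzyloxy)-3,5-dimethoxybenzyl]-3-{[4-(benzyloxy)-3-methoxyphenyl](hydroxy)methyl}-3-hydroxydihydrofuran-2(3H)-one, via dilithium enediolate 18 (not isolated)
Conditions: LiN(iPr)2 (2.3 equiv), THF–DMPU, −78 → −40 °C; then 17, −78 °C; AcOH quench at −78 °C
Reagents that add atoms: none
Why: Intermolecular aldol addition of the α-oxido lactone enolate, where the aldehyde adds anti to the C4 arylmethyl group so the retained oxygen ends up cis to it, sets the quaternary C3; the carbinol epimers both go forward because that centre is removed in step 11.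

**Step 10**
Reactants: 19 (3R,4S)-4-[4-(benzyloxy)-3,5-dimethoxybenzyl]-3-{[4-(benzyloxy)-3-methoxyphenyl](hydroxy)methyl}-3-hydroxydihydrofuran-2(3H)-one
Product: 20 [4-(benzyloxy)-3-methoxyphenyl]{(3R,4S)-4-[4-(benzyloxy)-3,5-dimethoxybenzyl]-3-hydroxy-2-oxotetrahydrofuran-3-yl}methyl acetate
Conditions: Ac2O (1.5 equiv), pyridine, CH2Cl2, 0 °C → rt
Reagents that add atoms: acetic anhydride, CC(=O)OC(C)=O
Why: Selective O-acylation of the secondary benzylic alcohol (the hindered tertiary α-hydroxy lactone OH does not react without DMAP) turns the benzylic oxygen into a leaving group for hydrogenolysis.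

**Step 11**
Reactants: 20 [4-(benzyloxy)-3-methoxyphenyl]{(3R,4S)-4-[4-(benzyloxy)-3,5-dimethoxybenzyl]-3-hydroxy-2-oxotetrahydrofuran-3-yl}methyl acetate
Product: 21 (3S,4S)-3-hydroxy-4-(4-hydroxy-3,5-dimethoxybenzyl)-3-(4-hydroxy-3-methoxybenzyl)dihydrofuran-2(3H)-one (CNP0315014.1)
Conditions: H2 (3 bar), 10% Pd/C, EtOAc–AcOH (10:1), rt
Reagents that add atoms: none
Why: Catalytic hydrogenolysis cleaves both O-benzyl ethers and the electron-rich benzylic C–OAc bond without generating a free benzylic cation (which would cyclize onto the trioxygenated ring to an aryltetralin), leaving the tertiary alcohol, the lactone and both stereocentres intact.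

**Compound list**
1 | syringaldehyde (4-hydroxy-3,5-dimethoxybenzaldehyde) | COc1cc(C=O)cc(OC)c1O | starting material
2 | 4-(benzyloxy)-3,5-dimethoxybenzaldehyde | COc1cc(C=O)cc(OC)c1OCc1ccccc1 | intermediate
3 | methyl (triphenylphosphoranylidene)acetate | COC(=O)C=P(c1ccccc1)(c1ccccc1)c1ccccc1 | starting material
4 | methyl (E)-3-[4-(benzyloxy)-3,5-dimethoxyphenyl]prop-2-enoate | COC(=O)/C=C/c1cc(OC)c(OCc2ccccc2)c(OC)c1 | intermediate
5 | methyl 3-[4-(benzyloxy)-3,5-dimethoxyphenyl]propanoate | COC(=O)CCc1cc(OC)c(OCc2ccccc2)c(OC)c1 | intermediate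
6 | 3-[4-(benzyloxy)-3,5-dimethoxyphenyl]propanoic acid | OC(=O)CCc1cc(OC)c(OCc2ccccc2)c(OC)c1 | intermediate
7 | (S)-4-benzyloxazolidin-2-one | O=C1N[C@@H](Cc2ccccc2)CO1 | starting material
8 | 3-[4-(benzyloxy)-3,5-dimethoxyphenyl]propanoic pivalic anhydride | CC(C)(C)C(=O)OC(=O)CCc1cc(OC)c(OCc2ccccc2)c(OC)c1 | intermediate
9 | (S)-4-benzyl-3-{3-[4-(benzyloxy)-3,5-dimethoxyphenyl]propanoyl}oxazolidin-2-one | COc1cc(CCC(=O)N2[C@@H](Cc3ccccc3)COC2=O)cc(OC)c1OCc1ccccc1 | intermediate
10 | tert-butyl bromoacetate | CC(C)(C)OC(=O)CBr | starting material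
11 | sodium (Z)-1-[(4S)-4-benzyl-2-oxooxazolidin-3-yl]-3-[4-(benzyloxy)-3,5-dimethoxyphenyl]prop-1-en-1-olate (sodium Z-enolate of 9) | [Na+].[O-]/C(=C\Cc1cc(OC)c(OCc2ccccc2)c(OC)c1)N1[C@@H](Cc2ccccc2)COC1=O | intermediate
12 | tert-butyl (3R)-3-{[(4S)-4-benzyl-2-oxooxazolidin-3-yl]carbonyl}-4-[4-(benzyloxy)-3,5-dimethoxyphenyl]butanoate | CC(C)(C)OC(=O)C[C@@H](Cc1cc(OC)c(OCc2ccccc2)c(OC)c1)C(=O)N1[C@@H](Cc2ccccc2)COC1=O | intermediate
13 | tert-butyl (3R)-4-[4-(benzyloxy)-3,5-dimethoxyphenyl]-3-(hydroxymethyl)butanoate | CC(C)(C)OC(=O)C[C@@H](Cc1cc(OC)c(OCc2ccccc2)c(OC)c1)CO | intermediate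
14 | (R)-4-[4-(benzyloxy)-3,5-dimethoxybenzyl]dihydrofuran-2(3H)-one | O=C1C[C@@H](Cc2cc(OC)c(OCc3ccccc3)c(OC)c2)CO1 | intermediate
15 | potassium (R)-4-[4-(benzyloxy)-3,5-dimethoxybenzyl]-4,5-dihydrofuran-2-olate | [K+].[O-]C1=C[C@@H](Cc2cc(OC)c(OCc3ccccc3)c(OC)c2)CO1 | intermediate
16 | (3R,4S)-4-[4-(benzyloxy)-3,5-dimethoxybenzyl]-3-hydroxydihydrofuran-2(3H)-one (3,4-trans, major epimer) | O[C@H]1C(=O)OC[C@@H]1Cc1cc(OC)c(OCc2ccccc2)c(OC)c1 | intermediate
17 | 4-(benzyloxy)-3-methoxybenzaldehyde (O-benzylvanillin) | COc1cc(C=O)ccc1OCc1ccccc1 | starting material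
18 | dilithium (S)-4-[4-(benzyloxy)-3,5-dimethoxybenzyl]-4,5-dihydrofuran-2,3-bis(olate) | [Li+].[Li+].[O-]C1=C([O-])[C@@H](Cc2cc(OC)c(OCc3ccccc3)c(OC)c2)CO1 | intermediate
19 | (3R,4S)-4-[4-(benzyloxy)-3,5-dimethoxybenzyl]-3-{[4-(benzyloxy)-3-methoxyphenyl](hydroxy)methyl}-3-hydroxydihydrofuran-2(3H)-one (both carbinol epimers) | COc1cc(C(O)[C@@]2(O)C(=O)OC[C@@H]2Cc2cc(OC)c(OCc3ccccc3)c(OC)c2)ccc1OCc1ccccc1 | intermediate
20 | [4-(benzyloxy)-3-methoxyphenyl]{(3R,4S)-4-[4-(benzyloxy)-3,5-dimethoxybenzyl]-3-hydroxy-2-oxotetrahydrofuran-3-yl}methyl acetate (both epimers at the acetoxy carbon) | COc1cc(C(OC(C)=O)[C@@]2(O)C(=O)OC[C@@H]2Cc2cc(OC)c(OCc3ccccc3)c(OC)c2)ccc1OCc1ccccc1 | intermediate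
21 | (3S,4S)-3-hydroxy-4-(4-hydroxy-3,5-dimethoxybenzyl)-3-(4-hydroxy-3-methoxybenzyl)dihydrofuran-2(3H)-one | COc1cc(C[C@@]2(O)C(=O)OC[C@@H]2Cc2cc(OC)c(O)c(OC)c2)ccc1O | target

**Totals**
Total step count: 11. Longest linear sequence: 11 steps (1 → 21); 3, 7, 10 and 17 enter as purchased materials.

**Three steps most likely to fail**

Step 9 (dianion aldol). The second deprotonation next to an alkoxide may be incomplete, the aldolate may revert, and the facial selectivity at the new quaternary centre has to be confirmed (NOE between the C3 substituent and H-4). The fallback sets out from 16 and comes back at 19. Compound 16 is doubly deprotonated with LiN(iPr)2 and trapped with Me3SiCl to give the bis(silyl) enediol ether (S)-4-[4-(benzyloxy)-3,5-dimethoxybenzyl]-2,3-bis(trimethylsilyloxy)-4,5-dihydrofuran F1. This neutral, isolable nucleophile is then added to 17 under BF3·OEt2 in CH2Cl2 at −78 °C with a cold NaHCO3 quench (Mukaiyama aldol through an open transition state, same approach anti to the C4 group). Stirring the crude product with dilute aqueous HCl in THF removes the silyl groups and gives 19.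

Step 11 (hydrogenolysis of a benzylic acetate next to a quaternary carbon). The C–OAc cleavage may stall after the two debenzylations. The fallback sets out from 19 and comes back at 21. The secondary benzylic alcohol of 19 is converted with PhOC(S)Cl and pyridine in CH2Cl2 into the thionocarbonate O-{[4-(benzyloxy)-3-methoxyphenyl][(3R,4S)-4-[4-(benzyloxy)-3,5-dimethoxybenzyl]-3-hydroxy-2-oxotetrahydrofuran-3-yl]methyl} O-phenyl carbonothioate F2. Radical deoxygenation with Bu3SnH and AIBN in toluene at 90 °C (Barton–McCombie, no cation and so no Friedel–Crafts ring closure) gives (3S,4S)-3-[4-(benzyloxy)-3-methoxybenzyl]-4-[4-(benzyloxy)-3,5-dimethoxybenzyl]-3-hydroxydihydrofuran-2(3H)-one F3. Ordinary debenzylation (H2, 10% Pd/C, EtOAc, rt) then gives 21.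

Step 8 (enolate hydroxylation). Possible problems are self-condensation of the lactone enolate, addition of the enolate to the sulfonimine by-product, and over-oxidation. The fallback sets out from 14 and comes back at 16. Compound 14 is deprotonated with LiN(iPr)2 at −78 °C and O-silylated with Me3SiCl to give the silyl ketene acetal (R)-{[4-(4-(benzyloxy)-3,5-dimethoxybenzyl)-4,5-dihydrofuran-2-yl]oxy}trimethylsilane F4. Rubottom oxidation with mCPBA in CH2Cl2–hexane at −20 °C (epoxidation anti to the C4 group, then silyl migration) gives (3R,4S)-4-[4-(benzyloxy)-3,5-dimethoxybenzyl]-3-(trimethylsilyloxy)dihydrofuran-2(3H)-one F5. Aqueous citric acid in THF removes the silyl group and gives 16.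

**Further compounds**
F1 | step 9 | (S)-4-[4-(benzyloxy)-3,5-dimethoxybenzyl]-2,3-bis(trimethylsilyloxy)-4,5-dihydrofuran | C[Si](C)(C)OC1=C(O[Si](C)(C)C)[C@@H](Cc2cc(OC)c(OCc3ccccc3)c(OC)c2)CO1
F2 | step 11 | O-{[4-(benzyloxy)-3-methoxyphenyl][(3R,4S)-4-[4-(benzyloxy)-3,5-dimethoxybenzyl]-3-hydroxy-2-oxotetrahydrofuran-3-yl]methyl} O-phenyl carbonothioate | COc1cc(C(OC(=S)Oc3ccccc3)[C@@]2(O)C(=O)OC[C@@H]2Cc2cc(OC)c(OCc3ccccc3)c(OC)c2)ccc1OCc1ccccc1
F3 | step 11 | (3S,4S)-3-[4-(benzyloxy)-3-methoxybenzyl]-4-[4-(benzyloxy)-3,5-dimethoxybenzyl]-3-hydroxydihydrofuran-2(3H)-one | COc1cc(C[C@@]2(O)C(=O)OC[C@@H]2Cc2cc(OC)c(OCc3ccccc3)c(OC)c2)ccc1OCc1ccccc1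
F4 | step 8 | (R)-{[4-(4-(benzyloxy)-3,5-dimethoxybenzyl)-4,5-dihydrofuran-2-yl]oxy}trimethylsilane | C[Si](C)(C)OC1=C[C@@H](Cc2cc(OC)c(OCc3ccccc3)c(OC)c2)CO1
F5 | step 8 | (3R,4S)-4-[4-(benzyloxy)-3,5-dimethoxybenzyl]-3-(trimethylsilyloxy)dihydrofuran-2(3H)-one | C[Si](C)(C)O[C@H]1C(=O)OC[C@@H]1Cc1cc(OC)c(OCc2ccccc2)c(OC)c1
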